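## Retrosynthetic overview
1. Target 10 comes from acetylation of the C3 alcohol 9. Ketone 8 is reduced with equatorial-hydride delivery to set the cis Br/OH pair.
2. The spiro centre, the C5–C6 bond, the C4–Br and the exocyclic methylene form together in one anodic Br⁺-initiated cation–olefin spirocyclisation of the bisabolene-type alkenol 6. Ring A is formed last.
3. Alkenol 6 comes from a carbonyl-ene reaction of the isopropenyl group of 3 with prenal (4), then alkene isomerisation.
4. Ring B (C9 Br, C10 Cl) comes from limonene (1) via chlorohydrin 2 and a chloronium-assisted OH→Br exchange. Limonene's own stereocentre only biases the face of the first halohydrin; the resulting C9/C10 centres later direct spirocyclisation.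

Assumptions (each stated once):
- (R)-(+)-Limonene and prenal are commercial.
- Simple reagents are not numbered. They are given by name and SMILES in the steps.
- Stereodescriptors use spiro[5.5]undecane numbering. C2 is CHBr, C3 is CH–O, C6 is the spiro carbon, C8 is CHCl and C9 is C(Me)Br.

## Route

**Step 1**
Reactants: 1 (R)-(+)-limonene, CC1=CC[C@@H](CC1)C(C)=C
Product: 2 (1S,2S,4R)-2-chloro-1-methyl-4-(prop-1-en-2-yl)cyclohexan-1-ol, C[C@]1(O)CC[C@@H](C(C)=C)C[C@@H]1Cl
Conditions: NCS, H2O/acetone (1:3), 0 °C
Reagents that add atoms: N-chlorosuccinimide, ClN1C(=O)CCC1=O; water, O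
Why: Halohydrin formation occurs at the more nucleophilic trisubstituted ring alkene, with Markovnikov OH at the tertiary carbon. Cl⁺ adds to the face that gives the trans-diaxial chlorohydrin chair with the isopropenyl group equatorial, so C9/C10 configuration is dictated by limonene's C4.

**Step 2**
Reactants: 2 chlorohydrin
Product: 3 (1S,2S,4R)-1-bromo-2-chloro-1-methyl-4-(prop-1-en-2-yl)cyclohexane, C[C@]1(Br)CC[C@@H](C(C)=C)C[C@@H]1Cl
Conditions: 48% aq. HBr, CH2Cl2, 0 °C, 15 min, vigorous stirring
Reagents that add atoms: hydrogen bromide, Br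
Why: This is SN1 substitution with neighbouring-group participation. Ionisation of the tertiary alcohol is assisted by the anti-periplanar axial chlorine (chloronium), and bromide closes at the tertiary carbon from the face opposite Cl. The net result is retention, giving the trans-diaxial Br/Cl pair of the target.

**Step 3**
Reactants: 3 bromochloride; 4 prenal (3-methylbut-2-enal), CC(C)=CC=O
Product: 5 2-[(1R,3S,4S)-4-bromo-3-chloro-4-methylcyclohexyl]-6-methylhepta-1,5-dien-4-ol (C4 epimers), C[C@]1(Br)CC[C@@H](C(=C)CC(O)C=C(C)C)C[C@@H]1Cl
Conditions: Me2AlCl (1.5 equiv), CH2Cl2, −78 → −30 °C; then aq. Rochelle salt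
Reagents that add atoms: none (prenal is the reactant)
Why: Lewis-acid-promoted carbonyl-ene reaction. The aldehyde carbon bonds to the =CH2 terminus of the isopropenyl group and the methyl hydrogen is transferred, giving the homoallylic alcohol with an exocyclic methylene. The new carbinol centre is an epimeric mixture, which is harmless because it is oxidised in Step 6.

**Step 4**
Reactants: 5 ene adduct
Product: 6 2-[(3S,4S)-4-bromo-3-chloro-4-methylcyclohexylidene]-6-methylhept-5-en-4-ol (E/Z mixture and C4 epimers), C[C@]1(Br)CCC(=C(C)CC(O)C=C(C)C)C[C@@H]1Cl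
Conditions: achiral Co(salen) (5 mol%), PhSiH3 (10 mol%), PhMe, 25 °C
Reagents that add atoms: none
Why: Metal-hydride hydrogen-atom-transfer alkene isomerisation moves the 1,1-disubstituted alkene to the thermodynamically preferred tetrasubstituted C6=C1 position (a γ-bisabolene-type nucleophile). This makes limonene's C4 (C6) sp², so the stereochemical information now resides in C9/C10.

**Step 5**
Reactants: 6 tetrasubstituted alkenol
Product: 7 (2R,6R,8S,9S)-2,9-dibromo-8-chloro-1,1,9-trimethyl-5-methylidenespiro[5.5]undecan-3-ol (C3 epimers), C=C1CC(O)[C@H](Br)C(C)(C)[C@@]12CC[C@](C)(Br)[C@@H](Cl)C2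
Conditions: Et4NBr (2.5 equiv), HFIP/CH2Cl2 (1:4), 2,6-di-tert-butylpyridine (2 equiv), undivided cell, graphite(+)/Pt(−), 4 mA, 0 °C, 2.2 F/mol
Reagents that add atoms: tetraethylammonium bromide, CC[N+](CC)(CC)CC.[Br-]
Why: Proposed new method: anodic oxidation of Br⁻ supplies a low steady-state Br⁺ equivalent that forms a reversible bromonium ion on the prenyl C4=C5 alkene. The tetrasubstituted C6=C1 alkene attacks C5 anti to bromine through a chair-like state, with Br equatorial and attack anti to the axial C8–Cl of ring B, to build the spiro C6–C5 bond between two quaternary carbons. The tertiary C1 cation then loses a methyl proton to give the exocyclic methylene. The closest known reaction types are bromonium-initiated cation–olefin polyene cyclisation with stoichiometric Br⁺ reagents and anodic alkene bromination. The electrochemical version on a tetrasubstituted, spiro-forming alkene bearing a tertiary bromide and secondary chloride has not been shown.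

**Step 6**
Reactants: 7 spiro alcohol (C3 epimers)
Product: 8 (2R,6R,8S,9S)-2,9-dibromo-8-chloro-1,1,9-trimethyl-5-methylidenespiro[5.5]undecan-3-one, C=C1CC(=O)[C@H](Br)C(C)(C)[C@@]12CC[C@](C)(Br)[C@@H](Cl)C2
Conditions: Dess–Martin periodinane, NaHCO3, CH2Cl2, 0 → 25 °C
Reagents that add atoms: none
Why: Oxidation of the secondary alcohol removes the uncontrolled C3 centre and converges both epimers to one ketone. The C2 bromide (C4 in the earlier numbering) is retained under these neutral conditions.

**Step 7**
Reactants: 8 ketone
Product: 9 (2R,3S,6R,8S,9S)-2,9-dibromo-8-chloro-1,1,9-trimethyl-5-methylidenespiro[5.5]undecan-3-ol, C=C1C[C@H](O)[C@H](Br)C(C)(C)[C@@]12CC[C@](C)(Br)[C@@H](Cl)C2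
Conditions: NaBH4, MeOH/CH2Cl2, −40 °C
Reagents that add atoms: none
Why: Hydride reduction. The axial C1 methyl of the gem-dimethyl group blocks axial attack at the ketone, so hydride enters equatorially. This gives the axial alcohol cis to the equatorial bromide, which is the (3S) configuration.

**Step 8**
Reactants: 9 alcohol
Product: 10 9-acetyllisoobtusol, (2R,3S,6R,8S,9S)-2,9-dibromo-8-chloro-1,1,9-trimethyl-5-methylidenespiro[5.5]undecan-3-yl acetate, C=C1C[C@H](OC(C)=O)[C@H](Br)C(C)(C)[C@@]12CC[C@](C)(Br)[C@@H](Cl)C2
Conditions: Ac2O, DMAP, pyridine, 0 → 25 °C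
Reagents that add atoms: acetic anhydride, CC(=O)OC(C)=O
Why: Simple O-acylation of the secondary alcohol; no stereocentre is touched.

## Compound list
1 | (R)-(+)-limonene | CC1=CC[C@@H](CC1)C(C)=C | starting material
2 | (1S,2S,4R)-2-chloro-1-methyl-4-(prop-1-en-2-yl)cyclohexan-1-ol | C[C@]1(O)CC[C@@H](C(C)=C)C[C@@H]1Cl | intermediate
3 | (1S,2S,4R)-1-bromo-2-chloro-1-methyl-4-(prop-1-en-2-yl)cyclohexane | C[C@]1(Br)CC[C@@H](C(C)=C)C[C@@H]1Cl | intermediate
4 | prenal (3-methylbut-2-enal) | CC(C)=CC=O | starting material
5 | 2-[(1R,3S,4S)-4-bromo-3-chloro-4-methylcyclohexyl]-6-methylhepta-1,5-dien-4-ol (carbinol epimers) | C[C@]1(Br)CC[C@@H](C(=C)CC(O)C=C(C)C)C[C@@H]1Cl | intermediate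
6 | 2-[(3S,4S)-4-bromo-3-chloro-4-methylcyclohexylidene]-6-methylhept-5-en-4-ol | C[C@]1(Br)CCC(=C(C)CC(O)C=C(C)C)C[C@@H]1Cl | intermediate
7 | spiro alcohol, C3 epimers (2R,6R,8S,9S) | C=C1CC(O)[C@H](Br)C(C)(C)[C@@]12CC[C@](C)(Br)[C@@H](Cl)C2 | intermediate
8 | spiro ketone | C=C1CC(=O)[C@H](Br)C(C)(C)[C@@]12CC[C@](C)(Br)[C@@H](Cl)C2 | intermediate
9 | 3-epi-free spiro alcohol (3S) | C=C1C[C@H](O)[C@H](Br)C(C)(C)[C@@]12CC[C@](C)(Br)[C@@H](Cl)C2 | intermediate
10 | 9-acetyllisoobtusol | C=C1C[C@H](OC(C)=O)[C@H](Br)C(C)(C)[C@@]12CC[C@](C)(Br)[C@@H](Cl)C2 | target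

## Totals
Total steps: 8. Longest linear sequence: 8 (prenal is a commercial partner added in Step 3).

## Three steps most likely to fail
1. **Step 5 (proposed new method).** Possible problems are direct bromination of the tetrasubstituted alkene, a 1:1 mixture of C4/C6 diastereomers from E/Z alkene isomers, and endocyclic alkene formation instead of the exocyclic methylene.
   - Fallback (known chemistry): close ring A by Brønsted/Lewis-acid cation–olefin cyclisation of 6 (for example SnCl4, CH2Cl2, −78 °C), which gives the C4-unsubstituted spirocycle.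
   - Then oxidise to the ring-A ketone and install the C4 bromide by ketone α-bromination, before repeating Steps 7–8.
2. **Step 4.** Co–H may be incompatible with the tertiary C–Br bond or the prenyl alkene, or isomerisation to the tetrasubstituted alkene may stall.
   - Fallback (known chemistry): build the alkene by olefination logic instead. Ozonolyse 3 to the methyl ketone, do a kinetic LDA aldol with prenal, protect the alcohol as TBS, form the thermodynamic enol triflate, and methylate it by Fe-catalysed Kumada coupling. Remove TBS to give 6.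
3. **Step 2.** Aqueous HBr may hydrobrominate the isopropenyl group before or alongside the tertiary-alcohol exchange.
   - Fallback (known chemistry): ozonolyse 2 to the methyl ketone, perform the HBr exchange on the alkene-free ketone, then restore the isopropenyl group by Petasis methylenation (Cp2TiMe2) to give 3.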